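**Assumptions (one line each)**
- The target is the trans-(7R,8R)-benzodioxane (C7 = benzylic carbon, C8 = CH–CH2OH). B-ring O3′ carries the benzylic C7, and O4′ (next to the 5′-OMe) carries C8.
- The (R)-diarylprolinol silyl ether is assigned to give the (2R,3S)-epoxy aldehyde from the usual facial model of its iminium ion. If the other enantiomer is obtained, the catalyst enantiomer is swapped.

**Retrosynthesis**
1. The flavone C-ring is made last, from a chalcone (Claisen–Schmidt, then I2/DMSO) built on a benzodioxane benzaldehyde. All benzyl groups are removed together at the end.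
2. The benzodioxane ring is closed by two C–O bonds onto a trans-3-aryl-glycidyl benzyl ether. C7–O3′ forms by SN2 opening of the epoxide at the benzylic carbon with inversion. C8–O4′ forms by intramolecular Mitsunobu with inversion, giving the trans-dioxane.
3. Both stereocentres derive from one trans-epoxide, made by organocatalytic iminium epoxidation of 4-O-benzyl coniferaldehyde with H2O2.
4. Ring order: oxirane, then 1,4-dioxane, then the γ-pyranone (C-ring) of the flavone.

**Route**

**Step 1**
Reactants: 1 (E)-coniferaldehyde (4-hydroxy-3-methoxycinnamaldehyde)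
Product: 2 (E)-4-(benzyloxy)-3-methoxycinnamaldehyde
Conditions: BnBr, K2CO3, DMF, rt, 12 h
Reagents that add atoms: benzyl bromide, BrCc1ccccc1
Why: Williamson O-benzylation masks the phenol so it survives the later base, Mitsunobu and epoxidation steps and is removed in the final hydrogenolysis.

**Step 2**
Reactants: 2
Product: 3 (2R,3S)-3-[4-(benzyloxy)-3-methoxyphenyl]oxirane-2-carbaldehyde
Conditions: (R)-2-{bis[3,5-bis(CF3)phenyl](TMSO)methyl}pyrrolidine (10 mol%), 35% aq. H2O2, CH2Cl2, rt, 16 h
Reagents that add atoms: hydrogen peroxide, OO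
Why: Jørgensen–Hayashi iminium-catalysed Weitz–Scheffer epoxidation; the shielded iminium ion takes HOO⁻ at Cβ on one face, and enamine collapse closes the trans-epoxide (this sets both C7 and C8).

**Step 3**
Reactants: 3
Product: 4 (2S,3S)-[3-(4-benzyloxy-3-methoxyphenyl)oxiran-2-yl]methanol
Conditions: NaBH4, MeOH/CH2Cl2, 0 °C, 30 min (telescoped from Step 2, aldehyde not purified)
Reagents that add atoms: none
Why: chemoselective aldehyde reduction fixes the configurationally labile α-centre before it can epimerise; the epoxide and benzyl ethers are untouched (the descriptor at C2 changes from R to S only because the CIP priorities change).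

**Step 4**
Reactants: 4
Product: 5 (2S,3S)-2-[(benzyloxy)methyl]-3-[4-(benzyloxy)-3-methoxyphenyl]oxirane
Conditions: NaH, BnBr, TBAI (cat.), THF, 0 °C to rt
Reagents that add atoms: benzyl bromide, BrCc1ccccc1
Why: Williamson etherification traps the primary alkoxide faster than Payne rearrangement; it protects C9–OH so that only the secondary C8–OH can take part in Step 6.

**Step 5**
Reactants: 5; 6 5-hydroxyvanillin (3,4-dihydroxy-5-methoxybenzaldehyde)
Product: 7 3-[(1R,2S)-3-(benzyloxy)-1-[4-(benzyloxy)-3-methoxyphenyl]-2-hydroxypropoxy]-4-hydroxy-5-methoxybenzaldehyde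
Conditions: Cs2CO3 (3 equiv), DMF, 80 °C, 24 h
Reagents that add atoms: none
Why: Proposed new method: Cs2CO3 drives 6 to the catechol dianion. The 4-O⁻ is a para-formyl-stabilised, ortho-OMe-hindered, weak nucleophile, so alkylation would normally occur there. The localised, unhindered 3-O⁻ of the dianion is far more nucleophilic and reverses that site preference. It opens the p-alkoxyaryl-activated benzylic epoxide carbon by SN2 with inversion, giving C7–O3′ (S→R at C7) and leaving the C8 alcohol (S) with CH2OBn on the chain. The closest known reactions are aryloxide opening of 3-aryl glycidic compounds at the benzylic carbon and site-selective alkylation of dihydroxybenzaldehydes.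

**Step 6**
Reactants: 7
Product: 8 (2R,3R)-3-[(benzyloxy)methyl]-2-[4-(benzyloxy)-3-methoxyphenyl]-5-methoxy-2,3-dihydro-1,4-benzodioxine-7-carbaldehyde
Conditions: PPh3, DIAD, THF, 0 °C to rt
Reagents that add atoms: none
Why: intramolecular Mitsunobu etherification; the acidic 4-OH (para-CHO) closes the 6-exo ring on the secondary C8–O–PPh3⁺ with inversion (S→R at C8), giving the trans-(R,R) dioxane.

**Step 7** (independent fragment, parallel to Steps 1–6)
Reactants: 9 2′,4′,6′-trihydroxyacetophenone
Product: 10 2′-hydroxy-4′,6′-bis(benzyloxy)acetophenone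
Conditions: BnBr (2.1 equiv), K2CO3, acetone, reflux
Reagents that add atoms: benzyl bromide, BrCc1ccccc1
Why: the chelated 2′-OH is the least reactive of the three, so selective 4′,6′-di-O-benzylation follows.

**Step 8**
Reactants: 8; 10
Product: 11 (E)-chalcone: 1-[2-hydroxy-4,6-bis(benzyloxy)phenyl]-3-[benzodioxanyl]prop-2-en-1-one
Conditions: 50% aq. KOH, EtOH, rt, 48 h
Reagents that add atoms: none
Why: Claisen–Schmidt condensation of the aryl methyl ketone with the aldehyde; the dioxane stereocentres are not acidic and are untouched.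

**Step 9**
Reactants: 11
Product: 12 5,7-bis(benzyloxy)flavone bearing the trans-benzodioxane, fully O-benzylated
Conditions: I2 (0.3 equiv), DMSO, 110 °C, 2 h
Reagents that add atoms: none
Why: I2/DMSO oxidative cyclisation of a 2′-hydroxychalcone (oxa-Michael then iodine/DMSO dehydrogenation) forms the C2=C3 flavone.

**Step 10**
Reactants: 12
Product: 13 5′-methoxyhydnocarpin (target)
Conditions: H2 (1 atm), 10% Pd/C, THF/MeOH, rt
Reagents that add atoms: none
Why: hydrogenolysis removes all four benzyl groups (three on phenols, one on the primary alcohol) and does not touch the stereocentres.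

**Compound list**
1 | (E)-coniferaldehyde | COc1cc(/C=C/C=O)ccc1O | starting material
2 | (E)-4-benzyloxy-3-methoxycinnamaldehyde | COc1cc(/C=C/C=O)ccc1OCc1ccccc1 | intermediate
3 | (2R,3S)-epoxy aldehyde | O=C[C@@H]1O[C@H]1c1ccc(OCc2ccccc2)c(OC)c1 | intermediate
4 | (2S,3S)-epoxy alcohol | OC[C@@H]1O[C@H]1c1ccc(OCc2ccccc2)c(OC)c1 | intermediate
5 | (2S,3S)-epoxy benzyl ether | O(Cc1ccccc1)C[C@@H]1O[C@H]1c1ccc(OCc2ccccc2)c(OC)c1 | intermediate
6 | 5-hydroxyvanillin | COc1cc(C=O)cc(O)c1O | starting material
7 | ring-opened aryl ether, (7R,8S) | O=Cc1cc(OC)c(O)c(O[C@H](c2ccc(OCc3ccccc3)c(OC)c2)[C@@H](O)COCc2ccccc2)c1 | intermediate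
8 | benzodioxane aldehyde, (7R,8R) | COc1cc([C@H]2Oc3cc(C=O)cc(OC)c3O[C@@H]2COCc2ccccc2)ccc1OCc1ccccc1 | intermediate
9 | 2′,4′,6′-trihydroxyacetophenone | CC(=O)c1c(O)cc(O)cc1O | starting material
10 | 2′-hydroxy-4′,6′-bis(benzyloxy)acetophenone | CC(=O)c1c(O)cc(OCc2ccccc2)cc1OCc1ccccc1 | intermediate
11 | chalcone | COc1cc([C@H]2Oc3cc(/C=C/C(=O)c4c(O)cc(OCc5ccccc5)cc4OCc4ccccc4)cc(OC)c3O[C@@H]2COCc2ccccc2)ccc1OCc1ccccc1 | intermediate
12 | tetrabenzyl flavone | COc1cc([C@H]2Oc3cc(-c4cc(=O)c5c(OCc6ccccc6)cc(OCc6ccccc6)cc5o4)cc(OC)c3O[C@@H]2COCc2ccccc2)ccc1OCc1ccccc1 | intermediate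
13 | 5′-methoxyhydnocarpin | COc1cc([C@H]2Oc3cc(-c4cc(=O)c5c(O)cc(O)cc5o4)cc(OC)c3O[C@@H]2CO)ccc1O | target

**Step count:** 10 steps in total (Steps 2 and 3 are telescoped in practice). The longest linear sequence is 9 steps (Steps 1–6, 8, 9, 10 from coniferaldehyde).

**Three steps most likely to fail**
1. **Step 5 (proposed new dianion-controlled regioselective opening).** The 4-O attack or C8 attack could give regioisomers. Fallback (known chemistry): allylate 6 selectively at the acidic 4-OH (allyl bromide, K2CO3), open epoxide 5 with the free 3-OH, remove the allyl group (Pd(PPh3)4, K2CO3, MeOH), then run Step 6. This moves regiocontrol from base-dependent nucleophilicity to a protecting group.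
2. **Step 6 (Mitsunobu cyclisation).** Elimination or a sluggish 6-exo closure could lower the yield. Fallback: from the 4-O-allyl version of 7, mesylate the C8–OH (MsCl, Et3N), remove the allyl group with Pd(0), and close the ring by Cs2CO3-mediated SN2 (Williamson, inversion at C8). This replaces the redox-neutral Mitsunobu mechanism with a discrete sulfonate displacement.
3. **Step 10 (global hydrogenolysis).** Benzylic C7–O cleavage or flavone C2=C3 reduction could occur. Fallback: remove the benzyl groups with BCl3/pentamethylbenzene in CH2Cl2 at −78 °C, a Lewis-acid cleavage with a cation scavenger instead of catalytic hydrogenolysis.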